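**Plan**

- Retrosynthetic cuts, in order: the four Si-based protecting groups; the ring olefin C5=C6 of the tetrahydrooxepine (ring-closing metathesis); the ether bond O1–C7 (O-allylation of the C2 carbinol); the bond from the quaternary ring carbon C2 to the phenacyl CH2 (aldol); the CH2–CH2 bond of the side-chain linker (dianion alkylation).
- Forward: the silyl enol ether of protected 2',5'-dihydroxyacetophenone adds to an α-keto ester whose ketone carbon becomes C2. The new carbinol oxygen becomes O1 by allylation with the C9 side-chain piece, the seven-membered ring closes at C5=C6, and fluoride unmasks phenols, alcohol and acid together.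
- Enabling feature: C2 carries O1 β to the aryl ketone and is bonded directly to the carboxyl carbon. The array O1–C2(CO2H)–CH2–C(=O)Ar is therefore the aldol of an aryl methyl ketone with an α-keto ester, and the 1,2-dicarbonyl unit of that keto ester chelates a chiral Cu(II) Lewis acid.
- Stereochemistry: the only stereocentre, C2 (R), is set in the aldol by the (R,R)-bis(oxazoline) ligand and no later step breaks a bond to it. The E side-chain olefin comes from SN2' chloride opening of isoprene monoxide. The ring olefin geometry is fixed by the ring.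

Key step: step 9

Remark: from the SMILES the stereocentre is (R), with CIP order O1 > CO2H > CH2C(=O)Ar > ring CH2; ring numbering used throughout is O1, C2 (quaternary), C3, C4, C5=C6, C7.

**Route**

Step 1
Reactants: 1 2',5'-dihydroxyacetophenone
Product: 2 1-[2,5-bis(tert-butyldimethylsilyloxy)phenyl]ethan-1-one
Conditions: TBSCl (2.5 equiv), imidazole (5 equiv), DMAP (cat.), DMF, rt → 40 °C
Reagents that add atoms: tert-butyldimethylsilyl chloride, CC(C)(C)[Si](C)(C)Cl
Why: Imidazole-promoted O-silylation of both phenols should proceed (the hydrogen-bonded 2'-OH more slowly, hence excess reagent and DMAP) and gives ethers that survive Lewis acid, catalytic Brønsted acid and Ru carbenes and fall to fluoride at the end.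

Step 2
Reactants: 2 1-[2,5-bis(tert-butyldimethylsilyloxy)phenyl]ethan-1-one
Product: 3 {1-[2,5-bis(tert-butyldimethylsilyloxy)phenyl]ethenyloxy}trimethylsilane
Conditions: TMSOTf (1.2 equiv), Et3N (1.5 equiv), CH2Cl2, 0 °C; non-aqueous work-up (pentane, filtration)
Reagents that add atoms: trimethylsilyl trifluoromethanesulfonate, C[Si](C)(C)OS(=O)(=O)C(F)(F)F
Why: Soft enolisation of a methyl ketone with a silyl triflate and an amine (silyl enol ether formation) can give only one regioisomer because the ketone has a single enolisable side.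

Step 3
Reactants: 4 oxalyl chloride; 5 2-(trimethylsilyl)ethanol (2.1 equiv)
Product: 6 bis[2-(trimethylsilyl)ethyl] oxalate
Conditions: pyridine (2.2 equiv), CH2Cl2, 0 °C → rt
Reagents that add atoms: none
Why: Double acylation of a primary alcohol by a diacid chloride (esterification) installs the fluoride-labile silylethyl ester at the outset, so that no basic ester hydrolysis is needed later.

Step 4
Reactants: 6 bis[2-(trimethylsilyl)ethyl] oxalate (1.3 equiv); 7 but-3-enylmagnesium bromide (THF solution)
Product: 8 2-(trimethylsilyl)ethyl 2-oxohex-5-enoate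
Conditions: THF/Et2O, −78 °C, Grignard added to the oxalate; quench at −78 °C with 1 M HCl
Reagents that add atoms: none
Why: Mono-addition of a Grignard reagent to a dialkyl oxalate stops at the magnesium hemiketal, which is stable at −78 °C and collapses to the α-keto ester only on acidic quench (standard α-keto ester synthesis).

Step 5
Reactants: 9 2-methyl-2-vinyloxirane (isoprene monoxide, racemic)
Product: 10 (E)-4-chloro-2-methylbut-2-en-1-ol
Conditions: TiCl4 (1 equiv), CH2Cl2, −90 → −78 °C; aqueous work-up
Reagents that add atoms: titanium tetrachloride, Cl[Ti](Cl)(Cl)Cl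
Why: Lewis acid activation of the vinyl epoxide with chloride delivery to the vinyl terminus (SN2' epoxide opening) should give the primary allylic chloride with the E trisubstituted olefin, as known for this substrate; any minor Z isomer would be removed by chromatography here or at 14.

Step 6
Reactants: 10 (E)-4-chloro-2-methylbut-2-en-1-ol
Product: 11 (E)-tert-butyl[(4-chloro-2-methylbut-2-en-1-yl)oxy]dimethylsilane
Conditions: TBSCl (1.1 equiv), imidazole (1.5 equiv), CH2Cl2, 0 °C
Reagents that add atoms: tert-butyldimethylsilyl chloride, CC(C)(C)[Si](C)(C)Cl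
Why: Silylation of the primary allylic alcohol is fast at 0 °C and leaves the allylic chloride untouched (silyl ether protection).

Step 7
Reactants: 12 2-methylprop-2-en-1-ol (methallyl alcohol, 1.5 equiv); 11 (E)-tert-butyl[(4-chloro-2-methylbut-2-en-1-yl)oxy]dimethylsilane
Product: 14 (E)-7-(tert-butyldimethylsilyloxy)-6-methyl-2-methylidenehept-5-en-1-ol, via dilithiated 2-methylprop-2-en-1-ol 13 (not isolated)
Conditions: n-BuLi (2 equiv per 12), TMEDA, Et2O, 0 °C → rt; then 11, THF, −78 → 0 °C; H2O
Reagents that add atoms: none
Why: Alkoxide-directed allylic lithiation of methallyl alcohol gives a C,O-dianion that is alkylated at carbon by the primary allylic chloride (dianion SN2 alkylation), the fully substituted γ-carbon of 11 suppressing SN2' attack and the E olefin being carried over unchanged.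

Step 8
Reactants: 14 (E)-7-(tert-butyldimethylsilyloxy)-6-methyl-2-methylidenehept-5-en-1-ol
Product: 15 (E)-7-(tert-butyldimethylsilyloxy)-6-methyl-2-methylidenehept-5-en-1-yl 2,2,2-trichloroacetimidate
Conditions: Cl3CCN (1.5 equiv), DBU (0.1 equiv), CH2Cl2, 0 °C; used after rapid filtration through deactivated silica
Reagents that add atoms: trichloroacetonitrile, N#CC(Cl)(Cl)Cl
Why: Base-catalysed addition of the alcohol to the electron-poor nitrile (trichloroacetimidate formation) turns the allylic alcohol into an electrophile that can be activated by catalytic acid instead of base.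

Step 9
Reactants: 3 {1-[2,5-bis(tert-butyldimethylsilyloxy)phenyl]ethenyloxy}trimethylsilane (1.2 equiv); 8 2-(trimethylsilyl)ethyl 2-oxohex-5-enoate
Product: 17 2-(trimethylsilyl)ethyl (R)-2-{2-[2,5-bis(tert-butyldimethylsilyloxy)phenyl]-2-oxoethyl}-2-hydroxyhex-5-enoate, via O-trimethylsilyl aldol adduct 16 (not isolated)
Conditions: Cu(OTf)2 / (R,R)-t-Bu-box [2,2'-isopropylidenebis((4R)-4-tert-butyl-2-oxazoline)] (10 mol %), THF, −78 °C; then 1 M HCl, THF, 0 °C
Reagents that add atoms: none
Why: Keto ester 8 binds the Cu(II)–bis(oxazoline) dication through its ketone and ester carbonyl oxygens in a distorted square-planar chelate, the CH2 terminus of enolsilane 3 adds through an open transition state to the activated ketone carbon (new bond C2–CH2), and silyl transfer then gives silyl ether 16 and frees the catalyst (Mukaiyama aldol addition). The closest known reaction type is the Cu(II)–bis(oxazoline)-catalysed enantioselective addition of aryl methyl ketone enolsilanes to pyruvate and to homologous primary-alkyl α-keto esters. No ring is closed in this step. The new stereocentre C2 is controlled by the ligand: a tert-butyl group blocks one face of the chelated ketone, and since the (S,S)-ligand is known to expose the si face and give (S)-carbinols of this substitution pattern, the (R,R)-ligand should expose the re face and give the (R)-carbinol (CIP order OH > CO2R > CH2C(O)Ar > butenyl). The step needs enantiofacial selectivity and attack at the ketone and not the ester carbonyl, and both follow from the two-point 1,2-dicarbonyl chelation, while the terminal olefin, the aryl silyl ethers and the silylethyl ester should not compete for copper. Dilute acid on work-up should cleave only the tertiary O–SiMe3 bond.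

Step 10
Reactants: 17 2-(trimethylsilyl)ethyl (R)-2-{2-[2,5-bis(tert-butyldimethylsilyloxy)phenyl]-2-oxoethyl}-2-hydroxyhex-5-enoate; 15 (E)-7-(tert-butyldimethylsilyloxy)-6-methyl-2-methylidenehept-5-en-1-yl 2,2,2-trichloroacetimidate (2–3 equiv)
Product: 18 2-(trimethylsilyl)ethyl (R)-2-{2-[2,5-bis(tert-butyldimethylsilyloxy)phenyl]-2-oxoethyl}-2-{[(E)-7-(tert-butyldimethylsilyloxy)-6-methyl-2-methylidenehept-5-en-1-yl]oxy}hex-5-enoate
Conditions: TfOH (5–10 mol %), CH2Cl2/cyclohexane, 4 Å MS, −20 → 0 °C
Reagents that add atoms: none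
Why: Acid-activated imidate O-alkylation etherifies the tertiary hydroxyl without forming an alkoxide, so retro-aldol cleavage of the β-hydroxy ketone is avoided; the 2-substituted allyl unit gives the same ether by SN2 or SN2' attack, and the C2–O bond is not broken, so the configuration is kept.

Step 11
Reactants: 18 2-(trimethylsilyl)ethyl (R)-2-{2-[2,5-bis(tert-butyldimethylsilyloxy)phenyl]-2-oxoethyl}-2-{[(E)-7-(tert-butyldimethylsilyloxy)-6-methyl-2-methylidenehept-5-en-1-yl]oxy}hex-5-enoate
Product: 19 2-(trimethylsilyl)ethyl (R)-2-{2-[2,5-bis(tert-butyldimethylsilyloxy)phenyl]-2-oxoethyl}-6-[(E)-5-(tert-butyldimethylsilyloxy)-4-methylpent-3-en-1-yl]-2,3,4,7-tetrahydrooxepine-2-carboxylate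
Conditions: Grubbs II catalyst (5–10 mol %), CH2Cl2 (2 mM), 40 °C
Reagents that add atoms: none
Why: Ring-closing metathesis starts at the terminal butenyl olefin and closes onto the 1,1-disubstituted allyl ether olefin to form C5=C6 of the seven-membered ring (helped by the fully substituted C2), the ring enforcing the cis arrangement of C4 and C7, while the trisubstituted side-chain olefin is too hindered to take part.

Step 12
Reactants: 19 2-(trimethylsilyl)ethyl (R)-2-{2-[2,5-bis(tert-butyldimethylsilyloxy)phenyl]-2-oxoethyl}-6-[(E)-5-(tert-butyldimethylsilyloxy)-4-methylpent-3-en-1-yl]-2,3,4,7-tetrahydrooxepine-2-carboxylate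
Product: 20 (R)-2-[2-(2,5-dihydroxyphenyl)-2-oxoethyl]-6-[(E)-5-hydroxy-4-methylpent-3-en-1-yl]-2,3,4,7-tetrahydrooxepine-2-carboxylic acid
Conditions: TBAF (6 equiv), THF, 0 °C → rt; cold 0.5 M HCl work-up
Reagents that add atoms: none
Why: Fluoride cleaves the three Si–O bonds and fragments the 2-(trimethylsilyl)ethyl ester to the carboxylate, ethene and fluorotrimethylsilane (global desilylation), the aryl silyl ethers going first so that the resulting ortho-phenoxide deactivates the ketone towards enolisation before the slower ester cleavage.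

**Compound list**

1 | 2',5'-dihydroxyacetophenone | CC(=O)c1cc(O)ccc1O | starting material
2 | 1-[2,5-bis(tert-butyldimethylsilyloxy)phenyl]ethan-1-one | CC(=O)c1cc(O[Si](C)(C)C(C)(C)C)ccc1O[Si](C)(C)C(C)(C)C | intermediate
3 | {1-[2,5-bis(tert-butyldimethylsilyloxy)phenyl]ethenyloxy}trimethylsilane | C=C(O[Si](C)(C)C)c1cc(O[Si](C)(C)C(C)(C)C)ccc1O[Si](C)(C)C(C)(C)C | intermediate
4 | oxalyl chloride | O=C(Cl)C(=O)Cl | starting material
5 | 2-(trimethylsilyl)ethanol | C[Si](C)(C)CCO | starting material
6 | bis[2-(trimethylsilyl)ethyl] oxalate | C[Si](C)(C)CCOC(=O)C(=O)OCC[Si](C)(C)C | intermediate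
7 | but-3-enylmagnesium bromide | C=CCC[Mg]Br | starting material
8 | 2-(trimethylsilyl)ethyl 2-oxohex-5-enoate | C=CCCC(=O)C(=O)OCC[Si](C)(C)C | intermediate
9 | 2-methyl-2-vinyloxirane (racemic) | CC1(C=C)CO1 | starting material
10 | (E)-4-chloro-2-methylbut-2-en-1-ol | C/C(=C\CCl)CO | intermediate
11 | (E)-tert-butyl[(4-chloro-2-methylbut-2-en-1-yl)oxy]dimethylsilane | C/C(=C\CCl)CO[Si](C)(C)C(C)(C)C | intermediate
12 | 2-methylprop-2-en-1-ol | CC(=C)CO | starting material
13 | dilithiated 2-methylprop-2-en-1-ol (C,O-dianion, not isolated) | [Li]CC(=C)CO[Li] | intermediate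
14 | (E)-7-(tert-butyldimethylsilyloxy)-6-methyl-2-methylidenehept-5-en-1-ol | C=C(CO)CC/C=C(\C)CO[Si](C)(C)C(C)(C)C | intermediate
15 | (E)-7-(tert-butyldimethylsilyloxy)-6-methyl-2-methylidenehept-5-en-1-yl 2,2,2-trichloroacetimidate | C=C(COC(=N)C(Cl)(Cl)Cl)CC/C=C(\C)CO[Si](C)(C)C(C)(C)C | intermediate
16 | 2-(trimethylsilyl)ethyl (R)-2-{2-[2,5-bis(tert-butyldimethylsilyloxy)phenyl]-2-oxoethyl}-2-(trimethylsilyloxy)hex-5-enoate (not isolated) | C=CCC[C@@](CC(=O)c1cc(O[Si](C)(C)C(C)(C)C)ccc1O[Si](C)(C)C(C)(C)C)(C(=O)OCC[Si](C)(C)C)O[Si](C)(C)C | intermediate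
17 | 2-(trimethylsilyl)ethyl (R)-2-{2-[2,5-bis(tert-butyldimethylsilyloxy)phenyl]-2-oxoethyl}-2-hydroxyhex-5-enoate | C=CCC[C@@](CC(=O)c1cc(O[Si](C)(C)C(C)(C)C)ccc1O[Si](C)(C)C(C)(C)C)(C(=O)OCC[Si](C)(C)C)O | intermediate
18 | 2-(trimethylsilyl)ethyl (R)-2-{2-[2,5-bis(tert-butyldimethylsilyloxy)phenyl]-2-oxoethyl}-2-{[(E)-7-(tert-butyldimethylsilyloxy)-6-methyl-2-methylidenehept-5-en-1-yl]oxy}hex-5-enoate | C=CCC[C@@](CC(=O)c1cc(O[Si](C)(C)C(C)(C)C)ccc1O[Si](C)(C)C(C)(C)C)(C(=O)OCC[Si](C)(C)C)OCC(=C)CC/C=C(\C)CO[Si](C)(C)C(C)(C)C | intermediate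
19 | 2-(trimethylsilyl)ethyl (R)-2-{2-[2,5-bis(tert-butyldimethylsilyloxy)phenyl]-2-oxoethyl}-6-[(E)-5-(tert-butyldimethylsilyloxy)-4-methylpent-3-en-1-yl]-2,3,4,7-tetrahydrooxepine-2-carboxylate | C/C(=C\CCC1=CCC[C@@](CC(=O)c2cc(O[Si](C)(C)C(C)(C)C)ccc2O[Si](C)(C)C(C)(C)C)(C(=O)OCC[Si](C)(C)C)OC1)CO[Si](C)(C)C(C)(C)C | intermediate
20 | (R)-2-[2-(2,5-dihydroxyphenyl)-2-oxoethyl]-6-[(E)-5-hydroxy-4-methylpent-3-en-1-yl]-2,3,4,7-tetrahydrooxepine-2-carboxylic acid | C/C(=C\CCC1=CCC[C@@](CC(=O)c2cc(O)ccc2O)(C(=O)O)OC1)CO | target

**Step count and risks**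

Total steps: 12. Longest linear sequence: 7 (steps 5, 6, 7, 8, 10, 11, 12).

Steps most likely to fail:

1. Step 10. The hindered tertiary hydroxyl, deactivated by the adjacent ester, may capture the protonated imidate too slowly, so that rearrangement of the imidate to the N-allyl trichloroacetamide and acid-induced dehydration of the β-hydroxy ketone take over. The fallback sets out from 14 and 17 and comes back at 18. Alcohol 14 would be acetylated (Ac2O, pyridine, DMAP, CH2Cl2) to (E)-7-(tert-butyldimethylsilyloxy)-6-methyl-2-methylidenehept-5-en-1-yl acetate F1. Carbinol 17 would be converted into its zinc alkoxide with Et2Zn (0.5 equiv) in THF and allylated with F1 under Pd(OAc)2 / 2-(di-tert-butylphosphino)biphenyl catalysis at rt. This is a π-allylpalladium etherification under neutral conditions; the covalent zinc alkoxide should resist retro-aldol cleavage, and the symmetric 2-substituted allyl unit allows only one regioisomer, 18.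

2. Step 9. The bulky ortho-silyloxy enolsilane or the longer keto-ester chain may disturb the square-planar chelate, leading to poor facial discrimination or slow turnover; the sense of induction is taken from the model and would have to be confirmed. The fallback sets out from 2 and 8 and comes back at 17. The lithium enolate of 2 (LiHMDS, THF, −78 °C) would be added to 8 and quenched cold to give racemic 2-(trimethylsilyl)ethyl 2-{2-[2,5-bis(tert-butyldimethylsilyloxy)phenyl]-2-oxoethyl}-2-hydroxyhex-5-enoate F2. Its enantiomers would be separated by preparative chromatography on a chiral stationary phase, the (R)-enantiomer being 17.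

3. Step 12. Basic fluoride may enolise the ketone and expel the ring oxygen (β-elimination, opening of the oxepine), after which the ortho-phenoxide can re-add to give a chromanone; cleavage of the ester may also stay incomplete. The fallback sets out from 19 and comes back at 20. The three silyl ethers would first be removed under acidic fluoride (HF·pyridine, pyridine, THF, 0 °C → rt) to give 2-(trimethylsilyl)ethyl (R)-2-[2-(2,5-dihydroxyphenyl)-2-oxoethyl]-6-[(E)-5-hydroxy-4-methylpent-3-en-1-yl]-2,3,4,7-tetrahydrooxepine-2-carboxylate F3. In F3 the free, hydrogen-bonded ortho-phenol deactivates the ketone and buffers the medium. The silylethyl ester would then be cleaved with anhydrous tris(dimethylamino)sulfonium difluorotrimethylsilicate (TASF) in DMF at 0 °C to give 20.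

**Further compounds**

F1 | step 10 | (E)-7-(tert-butyldimethylsilyloxy)-6-methyl-2-methylidenehept-5-en-1-yl acetate | C=C(COC(C)=O)CC/C=C(\C)CO[Si](C)(C)C(C)(C)C
F2 | step 9 | racemic 2-(trimethylsilyl)ethyl 2-{2-[2,5-bis(tert-butyldimethylsilyloxy)phenyl]-2-oxoethyl}-2-hydroxyhex-5-enoate | C=CCCC(CC(=O)c1cc(O[Si](C)(C)C(C)(C)C)ccc1O[Si](C)(C)C(C)(C)C)(C(=O)OCC[Si](C)(C)C)O
F3 | step 12 | 2-(trimethylsilyl)ethyl (R)-2-[2-(2,5-dihydroxyphenyl)-2-oxoethyl]-6-[(E)-5-hydroxy-4-methylpent-3-en-1-yl]-2,3,4,7-tetrahydrooxepine-2-carboxylate | C/C(=C\CCC1=CCC[C@@](CC(=O)c2cc(O)ccc2O)(C(=O)OCC[Si](C)(C)C)OC1)CO
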